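Start from the half.

all flasks: free catalyst 0.5 mol%
- Monday's: left-handed substrate 0.025 M; right-handed substrate 0.025 M; partner 2.2 equiv; racemization catalyst 0.088 mol%; temperature 12 °C; run made earlier
- Tuesday's: left-handed substrate 0.038 M; right-handed substrate 0.038 M; partner 2.2 equiv; racemization catalyst 0.088 mol%; temperature 29 °C; run made earlier
- Sunday's: left-handed substrate 0.050 M; right-handed substrate 0.050 M; partner 2.2 equiv; racemization catalyst 0.18 mol%; temperature 12 °C; run made earlier
- violet: left-handed substrate 0.050 M; right-handed substrate 0.050 M; partner 2.20 equiv; racemization catalyst 0.088 mol%; temperature 35 °C; time 40 min
- ochre: left-handed substrate 0.050 M; right-handed substrate 0.050 M; partner 2.20 equiv; racemization catalyst 0.088 mol%; temperature 20 °C; time 40 min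
- amber: left-handed substrate 0.050 M; right-handed substrate 0.050 M; partner 2.20 equiv; racemization catalyst 0.088 mol%; temperature 5 °C; time 40 min

- Monday's (time / min: left-handed product / %): 20.0: 19.8; 40.0: 30.5; 60.0: 37.1; 80.0: 41.9
- Tuesday's (time / min: left-handed product / %): 6.00: 29.6; 12.0: 40.7; 20.0: 48.4; 25.0: 51.3
- Sunday's (time / min: left-handed product / %): 10.0: 30.7; 25.0: 45.5; 50.0: 55.9; 80.0: 63.4

(readings scatter by 0.3 percentage points)

- free catalyst is single-handed; left-handed substrate and right-handed substrate are mirror images of each other, charged as a racemate, each of them at the stated concentration
- the numbers in the tables scatter with a standard deviation of 0.3 percentage points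

- the flask that comes out highest in amount of left-handed product, in percent of the left-handed substrate and right-handed substrate together charged, or "all alike" when all lie within 1.5 percentage points (violet / ochre / amber / all alike)
- left-handed product at the end, in percent of the left-handed substrate and right-handed substrate together charged, violet
- left-handed product at the end, in percent of the left-handed substrate and right-handed substrate together charged, ochre
- left-handed product at the end, in percent of the left-handed substrate and right-handed substrate together charged, amber

Anna reads these flasks as a plain kinetic resolution. Free catalyst consumes the left-handed substrate, so left-handed product stops near half of the racemate. She points to Monday's gains, which shrink from 11 points to 4.8 points per interval, and to Tuesday's 51.3% at 25.0 min. For her, warmth only reaches the half sooner.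

Boris reads a dynamic kinetic resolution and answers with Sunday's 63.4%, which stands 13 points above the half. For him, racemization feeds the product.

So take the fast step as over and let p be the fraction of the charged substrates not yet left-handed product. The feed constant κ, a pseudo-first-order constant, is the logarithmic fall of p per minute. Sunday's last two readings give κ = 0.00621 /min, and Tuesday's give 0.0116 /min. Both carry the scatter of the readings. If κ is taken as proportional to the concentration of racemization catalyst, warming from 12 °C to 29 °C multiplied it by 5.01.

My own reckoning, which is not the forecast's, goes as follows. Violet has Tuesday's loading at a higher concentration, so I scale κ to 0.0152 /min, leaving aside the last degrees of warming. Starting p at 0.5 gives left-handed product of 72.8% for violet.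

The forecast, on Boris's side, names violet, with 63.5% (60% to 67%), ochre 55% (52.5% to 57.5%) and amber 46% (42.5% to 48.5%): “Warmest wins, because racemization continues after the fast phase ends.” My violet figure lies above that range.

The simulation puts violet highest at 71.1%, with ochre at 56.1% and amber at 44.8%, so it sides with Boris; the forecast's violet is 7.6 points low and my figure 1.7 points high.

    left-handed substrate + racemization catalyst ⇌ right-handed substrate + racemization catalyst, rate k1*[racemization catalyst]*[left-handed substrate] forward; the back reaction follows from the equilibrium constant (k = 8.20 /M/s, Ea = 56.0 kJ/mol)
    partner + free catalyst + right-handed substrate → free catalyst + right-handed product (k = 1.61 /M²/s, Ea = 39.0 kJ/mol)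
    partner + racemization catalyst → spent catalyst (k = 2.97 × 10⁻⁴ /M/s, Ea = 84.0 kJ/mol)
    partner + free catalyst + left-handed substrate → free catalyst + left-handed product (k = 247 /M²/s, Ea = 41.0 kJ/mol)
    (constants at 35 °C)

Anna's region is amber at 40.0 min, where left-handed product stands at 44.8% with 94% of the charged right-handed substrate still there. Ochre, at 20 °C, lies roughly midway in temperature between Sunday's and Tuesday's runs, so take the geometric mean of their κ, each scaled to ochre's concentration of racemization catalyst: 0.00680 /min. Starting p at 0.5, that gives left-handed product of 61.9%, and ochre holds 56.1%.

The readings are simulated for substances that don't exist, noise included.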